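**Plan**

- Convention: germacrane numbering (C1 ketone, C3 carbinol, C4 and C10 methyl-bearing, C6 lactone carbinol, C8 angelate carbinol, C11–C13 acrylate unit on C7); β is the face of the C7–C11 bond, α the opposite face.
- Retrosynthesis: C3–OH from C3–SiMe2Ph; angelate off O8; the lactone O–C6 bond is cut to a C12 carboxylate plus an E C5=C6 olefin, with the carboxyl parked on O8 as a cis-fused 12,8-olide (itself from a 3-methylene-tetrahydrofuran); then C3–C4 is cut with C1–C6 reconnected (anionic oxy-Cope), and C1–C2 (silylvinyl addition) and C6–C5 (allylation) lead back to (R)-carvone.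
- Enabling feature: C7 carries the acrylate and sits between the two oxygenated carbons C6 and C8, so C12 can close a five-membered lactone to either; the C1 ketone, the unsubstituted C5 methylene and C6 are the oxy-Cope retron, which leaves the olefin exactly where the lactone oxygen must enter.
- Forward: the carvone six-membered ring (C1, C6–C10) gains a cis-fused ether ring on C7/C8, the C6 allyl group, the C9/C10 epoxide and the C1 silylvinyl group; oxy-Cope opens it to the ten-membered ring; ether to 12,8-lactone; transposition to the 12,6-lactone; angelate; C3–OH.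
- Stereochemistry: C7 from carvone; C8 by the tether; C10 by epoxidation anti to the fused ring; C1 (sacrificial) by addition anti to the epoxide; C3 and C4 by chair oxy-Cope from C1/C6 with two (E)-termini; C6 from C7 in the key closure; C3–O by retentive C–Si oxidation.

Key step: step 12

**Route**

Step 1
Reactants: 1 (R)-(−)-carvone
Product: 2 (R)-10-hydroxycarvone
Conditions: SeO2 (0.3 equiv), t-BuOOH, CH2Cl2, rt
Reagents that add atoms: tert-butyl hydroperoxide, CC(C)(C)OO (oxygen relayed by SeO2)
Why: The Riley–Sharpless allylic hydroxylation (ene reaction then [2,3]-shift) should take the electron-rich 1,1-disubstituted isopropenyl group at its methyl rather than the electron-poor enone, as is known for carvone, and touches no stereocentre.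

Step 2
Reactants: 2 (R)-10-hydroxycarvone
Product: 3 cis-fused methylene-tetrahydrofuran enone (C8–O β)
Conditions: PhI(OAc)2, I2, cyclohexane/CH2Cl2, visible light, rt
Reagents that add atoms: none
Why: In this hypoiodite (Suárez) cycloetherification the C12 alkoxy radical should abstract the weak allylic C8–H (γ to the enone) through a six-membered transition state rather than the polarity-mismatched α-keto C6–H, and the resulting iodide or cation can only be closed by the tethered oxygen to a cis-fused ring, which fixes C8–O β.

Step 3
Reactants: 3 cis-fused methylene-tetrahydrofuran enone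
Product: 4 6α-allyl enone
Conditions: LiN(i-Pr)2, THF, −78 °C; allyl bromide, −78 to 0 °C
Reagents that add atoms: allyl bromide, C=CCBr
Why: Kinetic α′-enolate alkylation at C6 should place the allyl group trans to the C7 substituent (convex face of the cis-fused bicycle), as in 6-alkylations of carvone.

Step 4
Reactants: 4 6α-allyl enone
Product: 5 9α,10α-epoxy ketone
Conditions: H2O2 (30%), NaOH (cat.), MeOH, 0 °C
Reagents that add atoms: hydrogen peroxide, OO
Why: In this Weitz–Scheffer nucleophilic epoxidation the hydroperoxide should add to C9 anti to the adjacent β C8–O bond and the fused ring, so the oxirane oxygen is α on C9 and C10 (methyl β) as in carvone oxide, while the basic medium keeps C6 as the trans (α-allyl) epimer.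

Step 5
Reactants: 6 ethynyl(dimethyl)phenylsilane
Product: 7 (E)-tributyl[2-(dimethylphenylsilyl)ethenyl]stannane
Conditions: Bu3SnH, 2,2′-azobis(isobutyronitrile) (cat.), neat, 90 °C
Reagents that add atoms: tributyltin hydride, CCCC[SnH](CCCC)CCCC
Why: Radical hydrostannylation of a silylalkyne gives the (E)-1-stannyl-2-silylethene under thermodynamic control, the established entry to 2-silylvinyl anion equivalents.

Step 6
Reactants: 5 9α,10α-epoxy ketone; 7 (E)-tributyl[2-(dimethylphenylsilyl)ethenyl]stannane
Product: 9 epoxy alcohol (1α-OH; 1β-silylvinyl), via silylvinyllithium 8 (not isolated)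
Conditions: 7, n-BuLi, THF, −78 °C; then 5, −78 °C; H2O
Reagents that add atoms: none
Why: Tin–lithium exchange with retention of olefin geometry is followed by 1,2-addition to the α,β-epoxy ketone anti to the oxirane C–O bond (Felkin–Anh and steric control), which should give C1–OH α (cis to the epoxide) and the vinylsilane β, trans to the C6 allyl group.

Step 7
Reactants: 9 epoxy alcohol
Product: 10 1α,10α-diol (6α-allyl)
Conditions: LiBHEt3, THF, 0 °C to rt; H2O
Reagents that add atoms: none
Why: SN2 hydride opening of the trisubstituted epoxide at the less substituted C9 leaves the C10–O bond untouched, so the tertiary C10–OH stays α and is cis to C1–OH (a Payne shift is excluded because C1–O is cis to the oxirane).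

Step 8
Reactants: 10 1α,10α-diol (6α-allyl)
Product: 11 1α,10α-diol (6α-(E)-propenyl)
Conditions: Pd(dba)2 (3 mol%), P(t-Bu)3 (3 mol%), i-PrCOCl (3 mol%), toluene, 80 °C
Reagents that add atoms: none
Why: Palladium-hydride-catalysed one-position isomerisation of a terminal allyl group gives the (E)-propenyl group, while the 1,1-disubstituted allylic ether olefin and the vinylsilane should not insert.

Step 9
Reactants: 11 1α,10α-diol (6α-(E)-propenyl)
Product: 14 ten-membered hydroxy ketone (3β-Si; 4α-Me; E-5-ene), via dipotassium dialkoxide 12 (not isolated), via dipotassium enolate alkoxide 13 (not isolated)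
Conditions: KH, 18-crown-6, THF, 0 °C to rt; AcOH, −78 °C
Reagents that add atoms: none
Why: In this anionic oxy-Cope rearrangement the trans-diequatorial 1,2-dialkenyl alkoxide should react through a chair transition state, which gives the E C5=C6 olefin and relays the C1/C6 configuration to C3 (silyl β) and C4 (methyl α) because both (E)-termini sit equatorial, and the enolate is protonated to the C1 ketone.

Step 10
Reactants: 14 ten-membered hydroxy ketone
Product: 15 10α-acetate
Conditions: Ac2O, 4-(dimethylamino)pyridine, Et3N, CH2Cl2, 40 °C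
Reagents that add atoms: acetic anhydride, CC(=O)OC(C)=O
Why: Nucleophile-catalysed acylation of the only free hydroxyl (tertiary α-ketol) installs the C10 acetate before any other hydroxyl is set free and removes a transannular nucleophile.

Step 11
Reactants: 15 10α-acetate
Product: 16 cis-fused 12,8β-olide
Conditions: CrO3·2C5H5N (excess), CH2Cl2, rt
Reagents that add atoms: chromium trioxide, O=[Cr](=O)=O
Why: Chromium trioxide–pyridine oxidation of a 3-methylene-tetrahydrofuran to the α-methylene-γ-lactone is a known way to unveil this unit, and the C12–H bonds are the only ones both allylic and α to oxygen.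

Step 12
Reactants: 16 cis-fused 12,8β-olide
Product: 18 8β-hydroxy-12,6α-olide, via lithium seco-carboxylate 17 (not isolated)
Conditions: LiOH, THF/H2O, 0 °C; solvent exchange; pyridinium p-toluenesulfonate (1 equiv), 9-mesityl-10-methylacridinium tetrafluoroborate (5 mol%), 2,4,6-triisopropylbenzenethiol (20 mol%), ClCH2CH2Cl, 450 nm, rt
Reagents that add atoms: lithium hydroxide, [Li+].[OH-]
Why: Proposed new method: after saponification frees O8 and the C12 carboxylate, the photoexcited acridinium oxidises the carboxylate by single-electron transfer to a 2-alkylacryloyloxy radical, which loses CO2 only slowly (it would give a vinyl radical) and adds through oxygen to C6 of the C5=C6 olefin; the C5 radical then takes hydrogen from the arenethiol, and the thiyl radical is reduced by the acridine radical and reprotonated by pyridinium, so the cycle is redox-neutral. The closest known reaction types are the acridinium/thiol-catalysed hydro-lactonisation of alkenoic acids and the cyclisation of aroyloxy radicals onto olefins; new is a carboxyl radical of an acrylic acid adding to a ring-embedded 1,2-dialkyl olefin. The γ-lactone closes in the 5-exo-trig mode, attack at C5 (6-endo) being slower. C6 is set by C7: the carboxyl group lies on the outer face of the E-olefin, and the ring torsion C5=C6–C7–C8 of roughly 100° maps onto the trans-fused lactone (O6 α, H6 β), whereas a cis fusion would need roughly 30°. Both new bonds (O–C6 and H–C5) are made from the exposed outer face, so the closure does not rely on anti-addition across the medium ring. The step needs O–C6 bond formation to beat hydrogen abstraction from C8–H, decarboxylation and thiol addition to the methylene group; the short tether to the electron-rich olefin, the sp2 attachment of the carboxyl group and a hindered thiol used in catalytic amount should secure this.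

Step 13
Reactants: 18 8β-hydroxy-12,6α-olide
Product: 19 8β-angelate
Conditions: angelic acid, 2,4,6-trichlorobenzoyl chloride, Et3N, toluene, rt; then 18, 80 °C
Reagents that add atoms: angelic acid, C/C=C(/C)C(=O)O
Why: Yamaguchi-type mixed-anhydride esterification without nucleophilic catalyst is the standard way to make angelates without Z to E isomerisation, and C8–OH is the only free hydroxyl.

Step 14
Reactants: 19 8β-angelate
Product: 20 target CNP0141210.1
Conditions: Hg(OAc)2, AcOOH, AcOH, rt
Reagents that add atoms: peracetic acid, CC(=O)OO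
Why: Fleming–Tamao oxidation (ipso-mercuridesilylation of the phenyl group, then peracid oxidation of the C–Si bond) converts C3–SiMe2Ph into C3–OH with retention, giving 3β-OH, while the electron-poor olefins and the esters should be left alone.

**Compound list**

1 | (R)-(−)-carvone, (5R)-2-methyl-5-(prop-1-en-2-yl)cyclohex-2-en-1-one | CC1=CC[C@H](CC1=O)C(C)=C | starting material
2 | (R)-10-hydroxycarvone, (5R)-5-(3-hydroxyprop-1-en-2-yl)-2-methylcyclohex-2-en-1-one | CC1=CC[C@H](CC1=O)C(=C)CO | intermediate
3 | (3aR,7aR)-6-methyl-3-methylidene-3,3a,4,7a-tetrahydro-1-benzofuran-5(2H)-one (cis-fused; C8–O β, cis to C7–C11) | CC1=C[C@H]2OCC(=C)[C@H]2CC1=O | intermediate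
4 | 6α-allyl derivative of 3 (allyl on C6 trans to the C7–C11 bond) | CC1=C[C@H]2OCC(=C)[C@H]2[C@H](CC=C)C1=O | intermediate
5 | 9α,10α-epoxide of 4 (oxirane oxygen α, C10 methyl β) | C[C@@]12O[C@@H]1[C@H]1OCC(=C)[C@H]1[C@H](CC=C)C2=O | intermediate
6 | ethynyl(dimethyl)phenylsilane | C#C[Si](C)(C)c1ccccc1 | starting material
7 | (E)-tributyl[2-(dimethylphenylsilyl)ethenyl]stannane | CCCC[Sn](CCCC)(CCCC)/C=C/[Si](C)(C)c1ccccc1 | intermediate
8 | (E)-[2-(dimethylphenylsilyl)ethenyl]lithium | [Li]/C=C/[Si](C)(C)c1ccccc1 | intermediate (not isolated)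
9 | epoxy alcohol: 5 with 1α-OH and 1β-[(E)-2-(dimethylphenylsilyl)ethenyl] | C[C@@]12O[C@@H]1[C@H]1OCC(=C)[C@H]1[C@H](CC=C)[C@@]2(O)/C=C/[Si](C)(C)c1ccccc1 | intermediate
10 | 1α,10α-diol (C9 methylene, 10β-methyl, 6α-allyl, 1β-silylvinyl) | C[C@@]1(O)C[C@H]2OCC(=C)[C@H]2[C@H](CC=C)[C@@]1(O)/C=C/[Si](C)(C)c1ccccc1 | intermediate
11 | 1α,10α-diol with 6α-[(E)-prop-1-enyl] | C[C@@]1(O)C[C@H]2OCC(=C)[C@H]2[C@H](/C=C/C)[C@@]1(O)/C=C/[Si](C)(C)c1ccccc1 | intermediate
12 | dipotassium 1,10-dialkoxide of 11 | C[C@@]1([O-])C[C@H]2OCC(=C)[C@H]2[C@H](/C=C/C)[C@@]1([O-])/C=C/[Si](C)(C)c1ccccc1.[K+].[K+] | intermediate (not isolated)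
13 | dipotassium C1-enolate C10-alkoxide of the ring-expanded ketone | C[C@@]1([O-])C[C@H]2OCC(=C)[C@H]2/C=C/[C@H](C)[C@@H]([Si](C)(C)c2ccccc2)/C=C1\[O-].[K+].[K+] | intermediate (not isolated)
14 | (5E)-8β,12-epoxy-10α-hydroxy-3β-(dimethylphenylsilyl)germacra-5,11(13)-dien-1-one (4α-methyl, 10β-methyl, H-7α) | C[C@@]1(O)C[C@H]2OCC(=C)[C@H]2/C=C/[C@H](C)[C@@H]([Si](C)(C)c2ccccc2)CC1=O | intermediate
15 | 10α-acetate of 14 | C[C@@]1(OC(C)=O)C[C@H]2OCC(=C)[C@H]2/C=C/[C@H](C)[C@@H]([Si](C)(C)c2ccccc2)CC1=O | intermediate
16 | (5E)-10α-acetoxy-3β-(dimethylphenylsilyl)-1-oxogermacra-5,11(13)-dien-12,8β-olide (cis-fused lactone) | C[C@@]1(OC(C)=O)C[C@H]2OC(=O)C(=C)[C@H]2/C=C/[C@H](C)[C@@H]([Si](C)(C)c2ccccc2)CC1=O | intermediate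
17 | lithium (5E)-10α-acetoxy-8β-hydroxy-3β-(dimethylphenylsilyl)-1-oxogermacra-5,11(13)-dien-12-oate | C[C@@]1(OC(C)=O)C[C@@H](O)[C@@H](C(=C)C(=O)[O-])/C=C/[C@H](C)[C@@H]([Si](C)(C)c2ccccc2)CC1=O.[Li+] | intermediate (not isolated)
18 | 10α-acetoxy-8β-hydroxy-3β-(dimethylphenylsilyl)-1-oxogermacr-11(13)-en-12,6α-olide (4α-methyl, H-6β, H-7α; trans-fused lactone) | C=C1C(=O)O[C@@H]2C[C@H](C)[C@@H]([Si](C)(C)c3ccccc3)CC(=O)[C@](C)(OC(C)=O)C[C@@H](O)[C@@H]12 | intermediate
19 | 8β-angelate of 18 | C=C1C(=O)O[C@@H]2C[C@H](C)[C@@H]([Si](C)(C)c3ccccc3)CC(=O)[C@](C)(OC(C)=O)C[C@@H](OC(=O)/C(C)=C\C)[C@@H]12 | intermediate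
20 | CNP0141210.1, 10α-acetoxy-8β-angeloyloxy-3β-hydroxy-1-oxogermacr-11(13)-en-12,6α-olide (4α-methyl) | C=C1C(=O)O[C@@H]2C[C@H](C)[C@@H](O)CC(=O)[C@](C)(OC(C)=O)C[C@@H](OC(=O)/C(C)=C\C)[C@@H]12 | target

**Step count**

Total: 14 steps. Longest linear sequence: 13 steps (steps 1–4 and 6–14 from 1); step 5 prepares the side fragment.

**Steps most likely to fail, with fallbacks**

Step 12 (proposed new method). The carboxyl radical may lose CO2, or abstract hydrogen from C8–H instead of adding to C6. The thiol may add to the α-methylene group, by a radical or a conjugate path. The seco acid may also re-close to the 12,8-lactone before it is oxidised. The fallback uses known polar chemistry and sets out from 16. Saponification (LiOH, THF/H2O, 0 °C) gives carboxylate 17, and I2 with NaHCO3 in the same aqueous THF should effect a 5-exo iodolactonisation (anti addition) to the 5α-iodo-8β-hydroxy-12,6α-olide F1. Radical deiodination (Bu3SnH, Et3B/air, toluene, 0 °C, before the angelate is in place) then removes the iodine, and the route is rejoined at 18.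

Step 2. The allylic radical, iodide or cation at C8 may lose a proton from C7 and aromatise to the phenol tautomer. The primary allylic alcohol may be over-oxidised to the enal, or acetate may trap C8. The fallback sets out from 2. Thermodynamic silylation (TBSCl, NaI, Et3N, MeCN, 60 °C) should give the extended dienol ether, silylated also on the primary alcohol, the bis-silyl dienol ether F2. NBS (THF, −78 °C) brominates the γ-carbon anti to the side chain to give the 8α-bromo enone F3. Bu4NF (THF, 0 °C) then frees the primary alkoxide, which displaces the bromide with inversion and returns the cis-fused ether 3.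

Step 11. The oxidant may abstract the doubly allylic C7–H or attack the ether methine C8–H, leading to olefin migration or ring cleavage instead of C12 oxidation. The fallback sets out from 15. An ene reaction with SeO2 (cat.)/t-BuOOH in CH2Cl2 is confined to the 1,1-disubstituted C11=C13 olefin and its α-alkoxy C12–H, and after the [2,3]-shift should give the C12 lactol F4. Fétizon oxidation (Ag2CO3 on Celite, benzene, reflux) converts the lactol into the lactone, and the route is rejoined at 16.

**Further compounds**

F1 | step 12 | 5α-iodo derivative of 18 (iodine anti to the lactone oxygen) | C=C1C(=O)O[C@@H]2[C@H](I)[C@H](C)[C@@H]([Si](C)(C)c3ccccc3)CC(=O)[C@](C)(OC(C)=O)C[C@@H](O)[C@@H]12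
F2 | step 2 | bis(tert-butyldimethylsilyl) extended dienol ether of 2 | CC1=C(O[Si](C)(C)C(C)(C)C)C[C@H](C(=C)CO[Si](C)(C)C(C)(C)C)C=C1
F3 | step 2 | 8α-bromo enone, primary TBS ether (bromine trans to the C7 side chain) | CC1=C[C@H](Br)[C@@H](C(=C)CO[Si](C)(C)C(C)(C)C)CC1=O
F4 | step 11 | C12 lactol of 15 (anomeric mixture) | C[C@@]1(OC(C)=O)C[C@H]2OC(O)C(=C)[C@H]2/C=C/[C@H](C)[C@@H]([Si](C)(C)c2ccccc2)CC1=O
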